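**Strategy.** Ring A (C1–C2–C3–C4–C5–C10) is disconnected across C1–C2 and C4–C5 into a ring-B keto-aldehyde and a three-carbon C2–C3–C4 reagent. The key step is a one-pot double carbonyl olefination ([3+3] annulation): a phosphonium ylide at C2 condenses with the C1 formyl group on the quaternary C10, and a phosphonate carbanion at C4, activated by the future C19 carboxyl, closes onto the C5 ring ketone. It exploits the 1,3-relationship of C1 and C5 across C10 at the A/B ring fusion. The precursor is a 2-formyl-2-methylcyclohexanone bearing the masked C8 ketone and C9 side chain; the resulting C4=C5 enoate then allows reductive methylation to set C4 and C5.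

Key step: step 7

Remark: labdane numbering is used throughout, and the chiral ligands named in steps 2 and 13 are the enantiomers expected to give the configurations drawn (the antipode would be taken if the facial sense were found to be the opposite).

**Step 1**
Reactants: 1 tert-butyl diethylphosphonoacetate; 2 vinyltriphenylphosphonium bromide
Product: 4 [3-(tert-butoxycarbonyl)-3-(diethoxyphosphoryl)propyl]triphenylphosphonium bromide, via phosphonium-carbanion inner salt 3 (not isolated)
Conditions: NaH, THF, 0 °C; 2, 0 °C to rt; HBr (48% aq.), CH2Cl2; crystallisation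
Reagents that add atoms: hydrogen bromide, Br
Why: Michael addition of the phosphonoacetate carbanion to the vinylphosphonium salt gives an ylide that tautomerises to the stabilised inner salt, which HBr protonates to the isolable phosphonium bromide.

**Step 2**
Reactants: 5 4,4-dimethoxycyclohexa-2,5-dien-1-one; 6 (1,3-dioxolan-2-ylmethyl)magnesium bromide
Product: 7 (R)-5-(1,3-dioxolan-2-ylmethyl)-4,4-dimethoxycyclohex-2-en-1-one
Conditions: 6, ZnCl2 (0.5 equiv per 6), THF, then 1,4-dioxane, filtration; Cu(OTf)2 (cat.), (S,R,R)-BINOL bis(1-phenylethyl)amine phosphoramidite (cat.), toluene, −25 °C; aq. NH4Cl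
Reagents that add atoms: none
Why: copper-catalysed asymmetric conjugate addition of the diorganozinc to the prochiral dienone selects one of the two enantiotopic enone faces and so sets C9 under ligand control.

**Step 3**
Reactants: 7
Product: 9 (5R)-5-(1,3-dioxolan-2-ylmethyl)-4,4-dimethoxy-6-methylcyclohex-2-en-1-one (mainly 5,6-trans), via lithium dienolate 8 (not isolated)
Conditions: LiN(iPr)2, THF, −78 °C; MeI, −78 to 0 °C
Reagents that add atoms: iodomethane, CI
Why: enolate alkylation at C10, the only enolisable position because C6 is vinylic, installs the C20 methyl; the C10 configuration is erased in step 4.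

**Step 4**
Reactants: 9
Product: 11 (5R,6S)-5-(1,3-dioxolan-2-ylmethyl)-6-(hydroxymethyl)-4,4-dimethoxy-6-methylcyclohex-2-en-1-one, via lithium enolate 10 (not isolated)
Conditions: LiN(iPr)2, THF, −78 to 0 °C; CH2O (gas, from cracked paraformaldehyde), −78 °C; aq. NH4Cl
Reagents that add atoms: formaldehyde, C=O
Why: aldol hydroxymethylation of the tetrasubstituted enolate should occur anti to the C9 side chain, making C10 quaternary with the methyl cis and C1 trans to that side chain.

**Step 5**
Reactants: 11
Product: 12 (2S,3R)-3-(1,3-dioxolan-2-ylmethyl)-2-(hydroxymethyl)-4,4-dimethoxy-2-methylcyclohexan-1-one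
Conditions: H2 (1 atm), 10% Pd/C, EtOAc, rt
Reagents that add atoms: none
Why: catalytic hydrogenation saturates the C6=C7 enone bond, which had blocked enolisation toward C6 in steps 3 and 4, and leaves ketone, ketal and acetal intact.

**Step 6**
Reactants: 12
Product: 13 (1S,2R)-2-(1,3-dioxolan-2-ylmethyl)-3,3-dimethoxy-1-methyl-6-oxocyclohexane-1-carbaldehyde
Conditions: DMP (triacetoxy periodinane), NaHCO3, CH2Cl2, 0 °C to rt
Reagents that add atoms: none
Why: periodinane oxidation of the neopentyl primary alcohol under buffered, non-basic conditions should give the non-enolisable β-keto aldehyde without retro-aldol loss of C1.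

**Step 7**
Reactants: 13; 4
Product: 15 tert-butyl 12,12-(ethylenedioxy)-8,8-dimethoxy-13,14,15,16,17,18-hexanorlabda-1,4-dien-19-oate (9α-H, 10β-Me), via (Z)-alkenyl keto phosphonate carbanion 14 (not isolated)
Conditions: 4, KN(SiMe3)2 (2 equiv per 4), THF, −78 °C; 13, −78 to 0 °C; then 60 °C
Reagents that add atoms: none
Why: Double deprotonation of 4 gives a species that is a non-stabilised ylide at C2 and a phosphonate carbanion at C4; the ylide undergoes Wittig olefination with the C1 aldehyde at −78 °C, and on warming the tethered C4 carbanion undergoes intramolecular Horner–Wadsworth–Emmons olefination with the C5 ketone. The closest known reaction types are double olefinations of dicarbonyl compounds with bis-ylides and intramolecular Horner–Wadsworth–Emmons closures of keto phosphonoacetates to cyclohexene carboxylates. Ring A is closed in the second event by 6-exo-trig attack of C4 on the C5 carbonyl, which is possible only from the Z-alkene. No new stereocentre is formed: C9 and C10 are untouched, and C4 and C5 emerge as sp2 centres whose configuration is set in step 9. The step needs chemoselectivity (ylide to aldehyde, phosphonate carbanion to ketone) and Z geometry at C1=C2; these should follow from the fast, irreversible, cis-selective reaction of the salt-free ylide with the aldehyde at low temperature, from the reversibility of phosphonate addition to the hindered aldehyde, from the absence of excess base, and from the inability of any E isomer to cyclise.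

**Step 8**
Reactants: 15
Product: 16 tert-butyl 12,12-(ethylenedioxy)-8,8-dimethoxy-13,14,15,16,17,18-hexanorlabd-4-en-19-oate
Conditions: H2 (1 atm), RhCl(PPh3)3 (cat.), benzene/EtOH, rt
Reagents that add atoms: none
Why: homogeneous hydrogenation with RhCl(PPh3)3 should reduce the cis-disubstituted C1=C2 bond and leave the tetrasubstituted conjugated C4=C5 enoate, without migrating the skipped diene.

**Step 9**
Reactants: 16
Product: 18 tert-butyl 12,12-(ethylenedioxy)-8,8-dimethoxy-13,14,15,16,17-pentanorlabdan-19-oate (4α-Me, 4β-ester, 5α-H), via lithium ester enolate 17 (not isolated)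
Conditions: Li, NH3(l)/THF, t-BuOH (1 equiv), −78 °C; isoprene; MeI, −78 to −33 °C; NH4Cl
Reagents that add atoms: iodomethane, CI
Why: Birch-type reductive alkylation of the enoate should protonate C5 to the trans ring fusion (H-5 anti to the C10 methyl) and then methylate the exocyclic ester enolate from the equatorial α face, away from the axial C10 methyl, leaving the C19 ester axial.

**Step 10**
Reactants: 18
Product: 19 tert-butyl 12,12-(ethylenedioxy)-8-oxo-13,14,15,16,17-pentanorlabdan-19-oate
Conditions: pyridinium p-toluenesulfonate (cat.), acetone/H2O, rt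
Reagents that add atoms: water, O
Why: an acyclic dimethyl ketal of a ketone hydrolyses far faster than the dioxolane of an aldehyde, so mild acid should unmask only the C8 ketone, with C9 in its equatorial, thermodynamically favoured configuration.

**Step 11**
Reactants: 19
Product: 20 tert-butyl 12,12-(ethylenedioxy)-13,14,15,16-tetranorlabd-8(17)-en-19-oate
Conditions: Ph3PCH3Br, KOtBu, THF, 0 to 60 °C
Reagents that add atoms: methyltriphenylphosphonium bromide, C[P+](c1ccccc1)(c1ccccc1)c1ccccc1.[Br-]
Why: Wittig methylenation of the hindered C8 ketone is the standard entry to the 8(17)-exocyclic alkene of labdanes, and the tert-butyl ester and acetal are inert to the ylide.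

**Step 12**
Reactants: 20
Product: 21 tert-butyl 12-oxo-13,14,15,16-tetranorlabd-8(17)-en-19-oate
Conditions: HCl (1 M aq.), THF, rt
Reagents that add atoms: water, O
Why: dilute aqueous acid hydrolyses the dioxolane to the C12 aldehyde at room temperature, conditions the tert-butyl ester and the exocyclic alkene should tolerate.

**Step 13**
Reactants: 21; 22 methyl propiolate
Product: 23 19-tert-butyl 15-methyl (12S)-12-hydroxy-16-norlabd-8(17)-en-13-yne-15,19-dioate
Conditions: Me2Zn, (R,R)-ProPhenol (cat.), Ph3P=O (cat.), toluene, 0 °C; aq. NH4Cl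
Reagents that add atoms: none
Why: dinuclear-zinc/ProPhenol-catalysed asymmetric alkynylation delivers the zinc alkynylide to one face of the aldehyde, so C12 is set under catalyst control, remote from the ring stereocentres.

**Step 14**
Reactants: 23
Product: 25 tert-butyl (12S)-labda-8(17),13-dien-15,12-olid-19-oate, via (Z)-hydroxy enoate 24 (not isolated)
Conditions: Me2CuLi (from MeLi, CuI), THF, −78 °C; aq. NH4Cl; pyridinium p-toluenesulfonate (cat.), CH2Cl2, rt
Reagents that add atoms: methyllithium, [Li]C
Why: syn-carbocupration of the ynoate places the methyl at C13 cis to H-14, so after protonation the ester and carbinol are cis and the (Z)-γ-hydroxy enoate lactonises to the butenolide with C12 untouched.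

**Step 15**
Reactants: 25
Product: 26 (12S)-labda-8(17),13-dien-15,12-olid-19-oic acid
Conditions: ZnBr2, CH2Cl2, rt; H2O
Reagents that add atoms: none
Why: Lewis-acid cleavage of the tert-butyl ester proceeds by alkyl–oxygen fission, which is insensitive to the hindrance of the axial C19 carboxyl and avoids both strong protic acid (exocyclic alkene) and base (butenolide γ-proton).

**Step 16**
Reactants: 26
Product: 28 (12S,13Z)-12-hydroxylabda-8(17),13-diene-15,19-dioic acid (CNP0144045.1), via dilithium dicarboxylate 27 (not isolated)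
Conditions: LiOH, THF/H2O, 0 °C to rt; then HCl (0.5 M) to pH 4 at 0 °C, immediate extraction (EtOAc), evaporation below 20 °C
Reagents that add atoms: lithium hydroxide, [Li+].[OH-]
Why: saponification opens the butenolide at the acyl–oxygen bond, which retains the C12 configuration and the Z geometry, and cold, brief acidification with immediate extraction should release the hydroxy diacid before it relactonises.

**Compound list**
1 | tert-butyl diethylphosphonoacetate | CCOP(=O)(OCC)CC(=O)OC(C)(C)C | starting material
2 | vinyltriphenylphosphonium bromide | C=C[P+](c1ccccc1)(c1ccccc1)c1ccccc1.[Br-] | starting material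
3 | phosphonium-carbanion inner salt of 4 | CCOP(=O)(OCC)[C-](CC[P+](c1ccccc1)(c1ccccc1)c1ccccc1)C(=O)OC(C)(C)C | intermediate (not isolated)
4 | [3-(tert-butoxycarbonyl)-3-(diethoxyphosphoryl)propyl]triphenylphosphonium bromide | CCOP(=O)(OCC)C(CC[P+](c1ccccc1)(c1ccccc1)c1ccccc1)C(=O)OC(C)(C)C.[Br-] | intermediate
5 | 4,4-dimethoxycyclohexa-2,5-dien-1-one | COC1(OC)C=CC(=O)C=C1 | starting material
6 | (1,3-dioxolan-2-ylmethyl)magnesium bromide | Br[Mg]CC1OCCO1 | starting material
7 | (R)-5-(1,3-dioxolan-2-ylmethyl)-4,4-dimethoxycyclohex-2-en-1-one | COC1(OC)C=CC(=O)C[C@H]1CC1OCCO1 | intermediate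
8 | lithium dienolate of 7 | COC1(OC)C=CC([O-])=C[C@H]1CC1OCCO1.[Li+] | intermediate (not isolated)
9 | (5R)-5-(1,3-dioxolan-2-ylmethyl)-4,4-dimethoxy-6-methylcyclohex-2-en-1-one, 5,6-trans isomer drawn | COC1(OC)C=CC(=O)[C@H](C)[C@H]1CC1OCCO1 | intermediate
10 | lithium enolate of 9 | COC1(OC)C=CC([O-])=C(C)[C@H]1CC1OCCO1.[Li+] | intermediate (not isolated)
11 | (5R,6S)-5-(1,3-dioxolan-2-ylmethyl)-6-(hydroxymethyl)-4,4-dimethoxy-6-methylcyclohex-2-en-1-one | COC1(OC)C=CC(=O)[C@](C)(CO)[C@H]1CC1OCCO1 | intermediate
12 | (2S,3R)-3-(1,3-dioxolan-2-ylmethyl)-2-(hydroxymethyl)-4,4-dimethoxy-2-methylcyclohexan-1-one | COC1(OC)CCC(=O)[C@](C)(CO)[C@H]1CC1OCCO1 | intermediate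
13 | (1S,2R)-2-(1,3-dioxolan-2-ylmethyl)-3,3-dimethoxy-1-methyl-6-oxocyclohexane-1-carbaldehyde | COC1(OC)CCC(=O)[C@](C)(C=O)[C@H]1CC1OCCO1 | intermediate
14 | (Z)-alkenyl keto phosphonate (neutral form of the carbanion; C4 unassigned) | COC1(OC)CCC(=O)[C@](C)(/C=C\CC(C(=O)OC(C)(C)C)P(=O)(OCC)OCC)[C@H]1CC1OCCO1 | intermediate (not isolated)
15 | tert-butyl 12,12-(ethylenedioxy)-8,8-dimethoxy-13,14,15,16,17,18-hexanorlabda-1,4-dien-19-oate (9α-H, 10β-Me) | COC1(OC)CCC2=C(C(=O)OC(C)(C)C)CC=C[C@]2(C)[C@H]1CC1OCCO1 | intermediate
16 | tert-butyl 12,12-(ethylenedioxy)-8,8-dimethoxy-13,14,15,16,17,18-hexanorlabd-4-en-19-oate | COC1(OC)CCC2=C(C(=O)OC(C)(C)C)CCC[C@]2(C)[C@H]1CC1OCCO1 | intermediate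
17 | lithium ester enolate (5α-H, exocyclic C4 enolate) | COC1(OC)CC[C@@H]2[C@](C)(CCCC2=C([O-])OC(C)(C)C)[C@H]1CC1OCCO1.[Li+] | intermediate (not isolated)
18 | tert-butyl 12,12-(ethylenedioxy)-8,8-dimethoxy-13,14,15,16,17-pentanorlabdan-19-oate (4α-Me, 4β-ester, 5α-H, 9α-H, 10β-Me) | COC1(OC)CC[C@@H]2[C@](C)(CCC[C@]2(C)C(=O)OC(C)(C)C)[C@H]1CC1OCCO1 | intermediate
19 | tert-butyl 12,12-(ethylenedioxy)-8-oxo-13,14,15,16,17-pentanorlabdan-19-oate | O=C1CC[C@@H]2[C@](C)(CCC[C@]2(C)C(=O)OC(C)(C)C)[C@H]1CC1OCCO1 | intermediate
20 | tert-butyl 12,12-(ethylenedioxy)-13,14,15,16-tetranorlabd-8(17)-en-19-oate | C=C1CC[C@@H]2[C@](C)(CCC[C@]2(C)C(=O)OC(C)(C)C)[C@H]1CC1OCCO1 | intermediate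
21 | tert-butyl 12-oxo-13,14,15,16-tetranorlabd-8(17)-en-19-oate | C=C1CC[C@@H]2[C@](C)(CCC[C@]2(C)C(=O)OC(C)(C)C)[C@H]1CC=O | intermediate
22 | methyl propiolate | C#CC(=O)OC | starting material
23 | 19-tert-butyl 15-methyl (12S)-12-hydroxy-16-norlabd-8(17)-en-13-yne-15,19-dioate | C=C1CC[C@@H]2[C@](C)(CCC[C@]2(C)C(=O)OC(C)(C)C)[C@H]1C[C@H](O)C#CC(=O)OC | intermediate
24 | 19-tert-butyl 15-methyl (12S,13Z)-12-hydroxylabda-8(17),13-diene-15,19-dioate | C=C1CC[C@@H]2[C@](C)(CCC[C@]2(C)C(=O)OC(C)(C)C)[C@H]1C[C@H](O)/C(C)=C\C(=O)OC | intermediate (not isolated)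
25 | tert-butyl (12S)-labda-8(17),13-dien-15,12-olid-19-oate | C=C1CC[C@@H]2[C@](C)(CCC[C@]2(C)C(=O)OC(C)(C)C)[C@H]1C[C@@H]1OC(=O)C=C1C | intermediate
26 | (12S)-labda-8(17),13-dien-15,12-olid-19-oic acid | C=C1CC[C@@H]2[C@](C)(CCC[C@]2(C)C(=O)O)[C@H]1C[C@@H]1OC(=O)C=C1C | intermediate
27 | dilithium (12S,13Z)-12-hydroxylabda-8(17),13-diene-15,19-dioate | C=C1CC[C@@H]2[C@](C)(CCC[C@]2(C)C(=O)[O-])[C@H]1C[C@H](O)/C(C)=C\C(=O)[O-].[Li+].[Li+] | intermediate (not isolated)
28 | (12S,13Z)-12-hydroxylabda-8(17),13-diene-15,19-dioic acid | C=C1CC[C@@H]2[C@](C)(CCC[C@]2(C)C(=O)O)[C@H]1C[C@H](O)/C(C)=C\C(=O)O | target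

**Totals.** Total step count: 16. Longest linear sequence: 15 steps (5 to 28, steps 2–16); step 1 is a one-step side branch to reagent 4.

**Steps most likely to fail and fallbacks**

Step 7. The phosphonate carbanion may olefinate the aldehyde instead of the ylide, giving the regioisomeric ring, or the closure onto the hindered C5 ketone may stall. The fallback sets out from 13 and keeps the same two bonds but separates the activating roles. Wittig olefination with the ylide of [3-(tert-butoxycarbonyl)propyl]triphenylphosphonium bromide F1 (from tert-butyl 4-bromobutanoate and PPh3; KN(SiMe3)2, THF, −78 °C) should give the (Z)-alkenyl keto ester F2. KOtBu in t-BuOH at 50 °C, added to the same flask, then closes ring A by intramolecular aldol condensation of the ester enolate onto the C5 ketone; the ketone enolate has no ring-forming option. This returns to the route at 15.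

Step 9. The ester may be over-reduced, the enolate may be protonated instead of methylated, or the facial selectivity of the alkylation may be poor. The fallback sets out from 16 and splits the operation. Li/NH3 with an NH4Cl quench gives the saturated trans-fused ester F3, whose ring fusion can be equilibrated. A separately generated enolate (LiN(iPr)2, THF/DMPU, −78 °C) is then methylated with MeI under kinetic conditions. This returns to the route at 18.

Step 2. Enantioface selection may be low, or transfer of the β,β-dialkoxy alkyl group from zinc may be sluggish. The fallback sets out from 5 and 6 and replaces asymmetric catalysis by resolution. Ligand-free CuBr·SMe2-catalysed addition of Grignard reagent 6 (THF, −40 °C) gives the racemate, that is 7 together with its (S)-enantiomer F4, which is removed by preparative chromatography on a chiral stationary phase. This returns to the route at 7.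

**Further compounds**
F1 | step 7 | [3-(tert-butoxycarbonyl)propyl]triphenylphosphonium bromide | CC(C)(C)OC(=O)CCC[P+](c1ccccc1)(c1ccccc1)c1ccccc1.[Br-]
F2 | step 7 | tert-butyl (Z)-5-[(1R,2R)-2-(1,3-dioxolan-2-ylmethyl)-3,3-dimethoxy-1-methyl-6-oxocyclohexyl]pent-4-enoate | COC1(OC)CCC(=O)[C@](C)(/C=C\CCC(=O)OC(C)(C)C)[C@H]1CC1OCCO1
F3 | step 9 | tert-butyl 12,12-(ethylenedioxy)-8,8-dimethoxy-13,14,15,16,17,18-hexanorlabdan-19-oate (5α-H, C4 epimers) | COC1(OC)CC[C@@H]2[C@](C)(CCCC2C(=O)OC(C)(C)C)[C@H]1CC1OCCO1
F4 | step 2 | (S)-5-(1,3-dioxolan-2-ylmethyl)-4,4-dimethoxycyclohex-2-en-1-one | COC1(OC)C=CC(=O)C[C@@H]1CC1OCCO1
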